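## Analysis of the target

Target 16 is a 2-arylbenzofuran: a benzofuran (ring A fused to the furan ring) with a free hydroxyl on C6, joined through C2 to C1' of a benzene ring B. Ring B is substituted on five of its six carbons: the benzofuranyl group on C1', 3-methylbut-2-enyl (prenyl) chains on C2' and C6', a hydroxyl on C3' and a methoxy group on C5'; only C4' carries hydrogen. There is no stereocentre, and because each side-chain alkene ends in two methyl groups there is no alkene geometry either, so the control needed is purely regiochemical. The sensitive elements are the C2' prenyl group, which lies next to the C3' hydroxyl and closes to a 2,2-dimethylchroman under acid, the nucleophilic C3 of the benzofuran, and the two electron-rich phenols. The difficulty lies in ring B: the C1'-C2 bond is flanked on both sides by carbon substituents, and the prenyl groups sit where electrophilic C-prenylation of a 5-arylresorcinol derivative would not put them (it would go to C4' or to oxygen). In addition, the oxygens on C3' and C5' must be told apart. The strategy rests on the three neighbouring carbons C2', C1' and C6': each needs one new C-C bond, C1' to an sp2 carbon and its two neighbours to CH2 groups, which is the ipso/ortho/ortho pattern that a Catellani reaction writes around the carbon of an aryl iodide.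

## Retrosynthetic reasoning

Target 16 is traced back to its bis(methoxymethyl) ether 15. The phenols are unmasked last because an ortho-prenylphenol is the most fragile arrangement in the molecule. Acetal protection is chosen because it should pass unchanged through the carbonate/palladium step, the desilylation, the oxidation and the ylide chemistry. The forward reaction has to cleave two aryl acetals without protonating a trisubstituted alkene.

In 15 both side-chain C=C bonds are cut, which leads to dialdehyde 12 and two equivalents of ylide 14, generated from phosphonium salt 13. The cut is made there because an allylic electrophile carrying the finished five-carbon chain cannot take part in the key step: zerovalent palladium would ionise it. The chain is therefore brought in as a saturated two-carbon unit and completed afterwards. Since both chains are identical, each operation is done on both in one flask. The forward reaction has to olefinate an enolisable arylacetaldehyde faster than it deprotonates it.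

Dialdehyde 12 goes back through diol 11 to bis(silyl ether) 10. No skeletal bond is cut here; only the oxidation level of the chain termini and their protection change. The silyl ethers are chosen because they come off under conditions that leave the aryl acetals alone.

Compound 10 is cut at three bonds at once, C2'-CH2, C6'-CH2 and C1'-C2, giving aryl iodide 3, two molecules of bromide 9 and boronate 8. These three bonds sit on adjacent ring carbons and all three fragments are simple. No other disconnection deals with the crowded C1' and both of its neighbours in one operation. The oxygen pattern is untouched, so the OMe/protected-OH differentiation is simply carried in by 3. The forward reaction has to alkylate both ortho C-H bonds before the ipso coupling takes place.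

Iodide 3 is traced through phenol 2 to the symmetrical diether 1. Removing one of two equivalent methyl groups distinguishes the two oxygens at the cheapest possible point, and no regiochemical question arises.

Boronate 8 is cut at the C2-B bond and traced through lithio compound 6 and borate 7 to ether 5, and from there to phenol 4. C2 carries the most acidic C-H of the benzofuran, so the boron is placed by deprotonation with no halogenation step.

## Alternatives that were turned down

Alternative 1: Ring A is disconnected at C7-C7a and C5-C6, which traces the benzofuran back to a trisubstituted furan, the diazomethyl ketone A1.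
- Forward key step: photolysis of A1 triggers a Wolff rearrangement in which the furyl group migrates. The resulting dienylketene closes by a six-electron electrocyclisation and tautomerises to phenol A2.
- For it: the C6 hydroxyl appears at the right carbon, free and without a protecting group, under neutral conditions. The crowded C1'-C2 bond need not be made by cross-coupling, since the furan can be assembled on an aryl carbonyl precursor. On these two points it is stronger than the chosen route.
- Against it: the key step builds the part of the molecule that can be bought as 4. The real problem, two prenyl groups flanking C1', is left to the synthesis of A1, a furan with three different substituents plus a diazoketone, which costs many steps and a hazardous diazoalkane. The carbene or ketene is also generated within reach of two nucleophilic trisubstituted alkenes, so cyclopropanation or [2+2] addition can compete. A2 has two equivalent methoxy groups, one of which must be cleaved at the end with the prenyl groups in place.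
- Comparison: the chosen route spends its key step on ring B itself, fixes the oxygen differentiation in step 1 and should need roughly half as many steps.

Alternative 2: The furan ring is cut at O1-C2 and the aryl-heteroaryl bond at C2-C1', giving the 2-(2,2-dibromovinyl)phenol A3 and the arylboronic acid A4.
- Forward key step: a copper catalyst closes A3 to the 2-bromobenzofuran A5 by intramolecular C-O coupling. In the same flask a palladium catalyst with a bulky biarylphosphine couples A5 with A4 to give A6.
- For it: both bond formations are established for their bond types and the assembly is convergent. The prenyl groups arrive intact, so no side-chain construction follows the coupling. In the reliability of the individual events it is at least as strong as the chosen route.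
- Against it: A4 is where the difficulty has gone. Two prenyl groups must still be placed beside a C1 substituent and not between the oxygens, and that problem stays unsolved. A doubly ortho-substituted, electron-rich boronic acid transmetallates slowly and protodeboronates easily, and its partner A5 is electron-rich as well. A6 again carries two methyl ethers, one of which has to be removed late.
- Comparison: the chosen strategy creates the 2,6-pattern in the same step as the aryl-heteroaryl bond and puts boron on the unhindered heteroaryl partner. The price is three steps of side-chain adjustment.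

Alternative 3: Ring B is disconnected at C1'-C2' and C5'-C6' into the prenyl-bearing diene A7 and the benzofuranylpropiolate A8.
- Forward key step: Diels-Alder addition of the electron-rich diene to the ynoate, then aromatisation by loss of one acetal methoxy group and of the silyl group, gives benzoate A9. In A9, C3' carries the free hydroxyl, C5' the methoxy group, C2' a prenyl chain and C6' an ester.
- For it: ring B is made with the OH/OMe differentiation built in, which is more direct than the demethylation and protection of the chosen route. One prenyl group is present from the start, and the regiochemistry follows from the polarity of both partners.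
- Against it: the two carbons that must bond first are both substituted (prenyl on the diene terminus, benzofuranyl on the β carbon of the ynoate), so the cycloaddition is slowed for a diene that is thermally and hydrolytically fragile. The second prenyl group is not formed: the C6' ester must be reduced, activated as a benzylic halide on a very electron-rich ring and coupled with a 2-methylpropenyl metal reagent. Meanwhile the acid-sensitive ortho-prenylphenol of A9 has to be protected. The two side chains are thus made by different chemistry and the route is longer.
- Comparison: the chosen route treats both chains identically and forms the three bonds around C1' at once. It gives up the built-in oxygen pattern and secures it instead by a two-step desymmetrisation.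

Key step: step 5

Assumption: compounds 1, 4, 9 and 13 are taken to be commercially available; bromide 9 is incorporated twice in step 5.

Step 1
Reactants: 1 1-iodo-3,5-dimethoxybenzene
Product: 2 3-iodo-5-methoxyphenol
Conditions: NaSEt (2 equiv), DMF, 120 °C, N2, light excluded; then aq. HCl
Reagents that add atoms: none
Why: Nucleophilic demethylation (SN2 attack of the soft thiolate on an O-methyl carbon); after the first cleavage the ring is an aryloxide, which makes loss of the second methyl group much slower, so the reaction should stop at the mono-phenol, and an unactivated aryl iodide is not substituted thermally by thiolate in the dark.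

Step 2
Reactants: 2 3-iodo-5-methoxyphenol
Product: 3 1-iodo-3-methoxy-5-(methoxymethoxy)benzene
Conditions: MOMCl, iPr2NEt, CH2Cl2, 0 °C to rt
Reagents that add atoms: chloromethyl methyl ether, COCCl
Why: Williamson-type O-alkylation of the phenol with a reactive α-chloro ether; the resulting acetal is inert to the base, desilylation, oxidation and ylide conditions that follow and is removable with mild acid.

Step 3
Reactants: 4 benzofuran-6-ol
Product: 5 6-(methoxymethoxy)benzofuran
Conditions: MOMCl, iPr2NEt, CH2Cl2, 0 °C to rt
Reagents that add atoms: chloromethyl methyl ether, COCCl
Why: The same O-alkylation masks the acidic phenol of ring A before the lithiation and gives both phenols the same protecting group, so that one final step frees them together.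

Step 4
Reactants: 5 6-(methoxymethoxy)benzofuran
Product: 8 2-[6-(methoxymethoxy)benzofuran-2-yl]-4,4,5,5-tetramethyl-1,3,2-dioxaborolane, via 2-lithio-6-(methoxymethoxy)benzofuran 6 (not isolated), via lithium benzofuranyl(isopropoxy)pinacolborate 7 (not isolated)
Conditions: n-BuLi (1.1 equiv), THF, −78 °C, 1 h; then 2-isopropoxy-4,4,5,5-tetramethyl-1,3,2-dioxaborolane, −78 °C to rt; aq. NH4Cl
Reagents that add atoms: 2-isopropoxy-4,4,5,5-tetramethyl-1,3,2-dioxaborolane, CC(C)OB1OC(C)(C)C(C)(C)O1
Why: Deprotonation of the most acidic C-H of the benzofuran (C2, next to the ring oxygen) followed by electrophilic borylation, the borate 7 losing isopropoxide on work-up; at −78 °C acetal-directed lithiation of ring A should be too slow to compete, and the pinacol ester is chosen because it resists protodeboronation better than the free boronic acid.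

Step 5
Reactants: 3 1-iodo-3-methoxy-5-(methoxymethoxy)benzene, 8 2-[6-(methoxymethoxy)benzofuran-2-yl]-4,4,5,5-tetramethyl-1,3,2-dioxaborolane, 9 (2-bromoethoxy)(tert-butyl)dimethylsilane
Product: 10 2-{2,6-bis[2-(tert-butyldimethylsilyloxy)ethyl]-3-methoxy-5-(methoxymethoxy)phenyl}-6-(methoxymethoxy)benzofuran
Conditions: Pd(OAc)2 (10 mol %), tri(2-furyl)phosphine (20 mol %), norbornene (2 equiv), Cs2CO3 (5 equiv), 9 (4 equiv), 8 (1.5 equiv, added over several hours), DMF/H2O 20:1, 60 °C
Reagents that add atoms: none
Why: Catellani reaction terminated by Suzuki coupling, the known three-component route from an aryl iodide, a primary alkyl bromide and an organoboron reagent to a 2,6-dialkylated biaryl. Zerovalent palladium adds to the C-I bond of 3, norbornene inserts on its exo face, and the norbornylpalladium, which has no syn β-hydrogen to lose, palladates the adjacent aryl C-H to give a five-membered palladacycle of divalent palladium. Bromide 9 adds to this electron-rich palladacycle by an SN2-type oxidative addition to give tetravalent palladium, reductive elimination forms the aryl-CH2 bond, and the sequence repeats at the other ortho carbon, so that C2'-CH2 and C6'-CH2 are both made. Only when both ortho positions are occupied does steric pressure expel norbornene by β-carbon elimination; the 2,6-dialkylarylpalladium left behind is too crowded to take the alkene up again, transmetallates with carbonate-activated boronate 8 and reductively eliminates the C1'-C2 bond. No ring is closed and no stereocentre is formed, so the selectivity required is one of order: ortho, ortho, then ipso. That order is secured by the fast insertion of the strained alkene (used in excess while 8 is fed in slowly) and by the fact that extrusion waits for the second ortho substituent. Each C-H bond that must react lies between the palladium-bearing carbon and an oxygen substituent; OMe and OCH2OMe are small, can turn away and make the ring electron-rich, which is why palladation there is judged feasible although it is at the crowded end of what this reaction tolerates. A prenyl halide could not replace 9 because zerovalent palladium would ionise it to an allyl complex, which is the reason for the saturated silyloxyethyl handle.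

Step 6
Reactants: 10 2-{2,6-bis[2-(tert-butyldimethylsilyloxy)ethyl]-3-methoxy-5-(methoxymethoxy)phenyl}-6-(methoxymethoxy)benzofuran
Product: 11 2-[2,6-bis(2-hydroxyethyl)-3-methoxy-5-(methoxymethoxy)phenyl]-6-(methoxymethoxy)benzofuran
Conditions: TBAF (2.5 equiv), THF, 0 °C to rt; aq. NH4Cl
Reagents that add atoms: none
Why: Fluoride-induced Si-O cleavage driven by the strength of the Si-F bond; the aryl acetals, the methyl ether and the benzofuran are inert to fluoride, so only the two primary alcohols should be released.

Step 7
Reactants: 11 2-[2,6-bis(2-hydroxyethyl)-3-methoxy-5-(methoxymethoxy)phenyl]-6-(methoxymethoxy)benzofuran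
Product: 12 2-[3-methoxy-5-(methoxymethoxy)-2,6-bis(2-oxoethyl)phenyl]-6-(methoxymethoxy)benzofuran
Conditions: Dess-Martin periodinane (2.5 equiv), CH2Cl2, 0 °C to rt; Na2S2O3/NaHCO3 wash; used crude at once
Reagents that add atoms: none
Why: Dess-Martin oxidation of both primary alcohols; the neutral, non-aqueous conditions stop at the aldehyde and avoid the base-induced enolisation and aldol reaction to which arylacetaldehydes are prone, which is also why the dialdehyde is not chromatographed.

Step 8
Reactants: 12 2-[3-methoxy-5-(methoxymethoxy)-2,6-bis(2-oxoethyl)phenyl]-6-(methoxymethoxy)benzofuran, 13 isopropyltriphenylphosphonium iodide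
Product: 15 2-[3-methoxy-5-(methoxymethoxy)-2,6-bis(3-methylbut-2-enyl)phenyl]-6-(methoxymethoxy)benzofuran, via isopropylidenetriphenylphosphorane 14 (not isolated)
Conditions: 13 (3.5 equiv), n-BuLi (3.3 equiv), THF, 0 °C; then 12, −78 °C to rt
Reagents that add atoms: none
Why: Double Wittig olefination with a non-stabilised ylide; the ylide carbon bears two identical methyl groups, so the new trisubstituted alkenes have no geometry to control, and slow addition of the dialdehyde to excess ylide at −78 °C should favour carbonyl addition over α-deprotonation.

Step 9
Reactants: 15 2-[3-methoxy-5-(methoxymethoxy)-2,6-bis(3-methylbut-2-enyl)phenyl]-6-(methoxymethoxy)benzofuran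
Product: 16 2-[3-hydroxy-5-methoxy-2,6-bis(3-methylbut-2-enyl)phenyl]benzofuran-6-ol
Conditions: HCl (2 M aq., catalytic), MeOH, rt to 40 °C, monitored; NaHCO3 quench
Reagents that add atoms: none
Why: Acid-catalysed acetal exchange with the solvent (protonation of the acetal, loss of the phenol, capture of the oxocarbenium ion by methanol); acetal cleavage needs far milder acid than protonation of a trisubstituted alkene, so dilute acid, moderate temperature and an early quench should free both phenols without closing the C3' hydroxyl onto the C2' prenyl group.

Compound list

1 | 1-iodo-3,5-dimethoxybenzene | COc1cc(I)cc(OC)c1 | starting material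
2 | 3-iodo-5-methoxyphenol | COc1cc(O)cc(I)c1 | intermediate
3 | 1-iodo-3-methoxy-5-(methoxymethoxy)benzene | COCOc1cc(I)cc(OC)c1 | intermediate
4 | benzofuran-6-ol | Oc1ccc2ccoc2c1 | starting material
5 | 6-(methoxymethoxy)benzofuran | COCOc1ccc2ccoc2c1 | intermediate
6 | 2-lithio-6-(methoxymethoxy)benzofuran | COCOc1ccc2cc([Li])oc2c1 | intermediate
7 | lithium 2-isopropoxy-2-[6-(methoxymethoxy)benzofuran-2-yl]-4,4,5,5-tetramethyl-1,3,2-dioxaborolan-2-uide | COCOc1ccc2cc([B-]3(OC(C)C)OC(C)(C)C(C)(C)O3)oc2c1.[Li+] | intermediate
8 | 2-[6-(methoxymethoxy)benzofuran-2-yl]-4,4,5,5-tetramethyl-1,3,2-dioxaborolane | COCOc1ccc2cc(B3OC(C)(C)C(C)(C)O3)oc2c1 | intermediate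
9 | (2-bromoethoxy)(tert-butyl)dimethylsilane | BrCCO[Si](C)(C)C(C)(C)C | starting material
10 | 2-{2,6-bis[2-(tert-butyldimethylsilyloxy)ethyl]-3-methoxy-5-(methoxymethoxy)phenyl}-6-(methoxymethoxy)benzofuran | COCOc1cc(OC)c(CCO[Si](C)(C)C(C)(C)C)c(-c2cc3ccc(OCOC)cc3o2)c1CCO[Si](C)(C)C(C)(C)C | intermediate
11 | 2-[2,6-bis(2-hydroxyethyl)-3-methoxy-5-(methoxymethoxy)phenyl]-6-(methoxymethoxy)benzofuran | COCOc1cc(OC)c(CCO)c(-c2cc3ccc(OCOC)cc3o2)c1CCO | intermediate
12 | 2-[3-methoxy-5-(methoxymethoxy)-2,6-bis(2-oxoethyl)phenyl]-6-(methoxymethoxy)benzofuran | COCOc1cc(OC)c(CC=O)c(-c2cc3ccc(OCOC)cc3o2)c1CC=O | intermediate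
13 | isopropyltriphenylphosphonium iodide | CC(C)[P+](c1ccccc1)(c1ccccc1)c1ccccc1.[I-] | starting material
14 | isopropylidenetriphenylphosphorane | CC(C)=P(c1ccccc1)(c1ccccc1)c1ccccc1 | intermediate
15 | 2-[3-methoxy-5-(methoxymethoxy)-2,6-bis(3-methylbut-2-enyl)phenyl]-6-(methoxymethoxy)benzofuran | COCOc1cc(OC)c(CC=C(C)C)c(-c2cc3ccc(OCOC)cc3o2)c1CC=C(C)C | intermediate
16 | 2-[3-hydroxy-5-methoxy-2,6-bis(3-methylbut-2-enyl)phenyl]benzofuran-6-ol | COc1cc(O)c(CC=C(C)C)c(-c2cc3ccc(O)cc3o2)c1CC=C(C)C | target

Total step count: 9.

Longest linear sequence: 7 steps (1 to 2 to 3 to 10 to 11 to 12 to 15 to 16; the branch from 4 through 5 and 8 is equally long).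

Least certain steps

Step 5 (key step). The most likely failure is incomplete ortho alkylation: palladation of a C-H bond squeezed between the palladium-bearing carbon and an alkoxy group may be slow. The un-alkylated or mono-alkylated arylpalladium would then couple with 8 too early or be reduced, and the 2-benzofuranyl boronate would meanwhile be lost by protodeboronation. The fallback sets out from 3 and returns at 15; it makes the bonds by classical halogen chemistry.
- Iodide 3 is brominated twice with N-bromosuccinimide in MeCN. Each bromine should enter para to one alkoxy group, that is at the two positions beside iodine, to give 2,4-dibromo-3-iodo-1-methoxy-5-(methoxymethoxy)benzene F1.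
- Suzuki coupling of F1 with boronate 8 (Pd(PPh3)4, K2CO3, aqueous DME, 60 °C) at the more reactive C-I bond gives 2-[2,6-dibromo-3-methoxy-5-(methoxymethoxy)phenyl]-6-(methoxymethoxy)benzofuran F2.
- Double Stille coupling with allyltributylstannane (Pd2(dba)3, P(t-Bu)3, CsF, dioxane, 100 °C) gives 2-[2,6-diallyl-3-methoxy-5-(methoxymethoxy)phenyl]-6-(methoxymethoxy)benzofuran F3.
- Cross-metathesis with 2-methylbut-2-ene (second-generation Grubbs catalyst, 40 °C) turns both allyl groups into prenyl groups and meets the route at 15, so steps 6 to 8 fall away.

Step 4. Lithiation may go partly to C7, which lies between the ring oxygen and the acetal oxygen, or the lithio compound may open if the temperature rises; the boronate may also lose boron during isolation. The fallback sets out from 5 and returns at 8. It is an iridium-catalysed C-H borylation ([Ir(OMe)(cod)]2, 4,4'-di-tert-butyl-2,2'-bipyridine, B2pin2, THF, 50 °C), which selects the furan α C-H without any organolithium. It makes no new compound (F0).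

Step 8. The basic ylide may deprotonate the arylacetaldehyde instead of adding to it, and the crude dialdehyde from step 7 may already have suffered aldol condensation or air oxidation. The fallback sets out from diol 11 and returns at 15; it exchanges the roles of carbonyl and ylide so that no arylacetaldehyde is ever made.
- Appel-type iodination (I2, PPh3, imidazole, CH2Cl2) gives 2-[2,6-bis(2-iodoethyl)-3-methoxy-5-(methoxymethoxy)phenyl]-6-(methoxymethoxy)benzofuran F4.
- Heating with PPh3 in MeCN gives the bis(phosphonium iodide) [3-methoxy-5-(methoxymethoxy)-2-(6-(methoxymethoxy)benzofuran-2-yl)-1,3-phenylene]bis(ethane-2,1-diyl)bis(triphenylphosphonium) diiodide F5.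
- NaN(SiMe3)2 in THF at −78 to 0 °C gives the bis-ylide 2-{3-methoxy-5-(methoxymethoxy)-2,6-bis[2-(triphenylphosphoranylidene)ethyl]phenyl}-6-(methoxymethoxy)benzofuran F6, which is trapped with acetone to give 15.

Step 9. Acid may add the C3' hydroxyl across the neighbouring prenyl double bond (ring closure to a chroman) or hydrate an alkene before both acetals are gone. The fallback sets out from 15 and returns at 16; it keeps the phenols masked for as long as acid is present.
- Me3SiOTf and 2,2'-bipyridyl in MeCN at 0 °C exchange the aryl acetals directly for silyl ethers, giving 2-[3-methoxy-2,6-bis(3-methylbut-2-enyl)-5-(trimethylsilyloxy)phenyl]-6-(trimethylsilyloxy)benzofuran F7.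
- F7 is hydrolysed with water at neutral pH to 16.

Further compounds

F1 | step 5 | 2,4-dibromo-3-iodo-1-methoxy-5-(methoxymethoxy)benzene | COCOc1cc(OC)c(Br)c(I)c1Br
F2 | step 5 | 2-[2,6-dibromo-3-methoxy-5-(methoxymethoxy)phenyl]-6-(methoxymethoxy)benzofuran | COCOc1cc(OC)c(Br)c(-c2cc3ccc(OCOC)cc3o2)c1Br
F3 | step 5 | 2-[2,6-diallyl-3-methoxy-5-(methoxymethoxy)phenyl]-6-(methoxymethoxy)benzofuran | COCOc1cc(OC)c(CC=C)c(-c2cc3ccc(OCOC)cc3o2)c1CC=C
F0 | step 4 | none | none
F4 | step 8 | 2-[2,6-bis(2-iodoethyl)-3-methoxy-5-(methoxymethoxy)phenyl]-6-(methoxymethoxy)benzofuran | COCOc1cc(OC)c(CCI)c(-c2cc3ccc(OCOC)cc3o2)c1CCI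
F5 | step 8 | [3-methoxy-5-(methoxymethoxy)-2-(6-(methoxymethoxy)benzofuran-2-yl)-1,3-phenylene]bis(ethane-2,1-diyl)bis(triphenylphosphonium) diiodide | COCOc1cc(OC)c(CC[P+](c2ccccc2)(c2ccccc2)c2ccccc2)c(-c2cc3ccc(OCOC)cc3o2)c1CC[P+](c1ccccc1)(c1ccccc1)c1ccccc1.[I-].[I-]
F6 | step 8 | 2-{3-methoxy-5-(methoxymethoxy)-2,6-bis[2-(triphenylphosphoranylidene)ethyl]phenyl}-6-(methoxymethoxy)benzofuran | COCOc1cc(OC)c(CC=P(c2ccccc2)(c2ccccc2)c2ccccc2)c(-c2cc3ccc(OCOC)cc3o2)c1CC=P(c1ccccc1)(c1ccccc1)c1ccccc1
F7 | step 9 | 2-[3-methoxy-2,6-bis(3-methylbut-2-enyl)-5-(trimethylsilyloxy)phenyl]-6-(trimethylsilyloxy)benzofuran | COc1cc(O[Si](C)(C)C)c(CC=C(C)C)c(-c2cc3ccc(O[Si](C)(C)C)cc3o2)c1CC=C(C)C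
A1 | alternative 1 | 2-diazo-1-{5-[3,5-dimethoxy-2,6-bis(3-methylbut-2-enyl)phenyl]-3-vinylfuran-2-yl}ethanone | [N-]=[N+]=CC(=O)c1oc(-c2c(CC=C(C)C)c(OC)cc(OC)c2CC=C(C)C)cc1C=C
A2 | alternative 1 | 2-[3,5-dimethoxy-2,6-bis(3-methylbut-2-enyl)phenyl]benzofuran-6-ol | COc1cc(OC)c(CC=C(C)C)c(-c2cc3ccc(O)cc3o2)c1CC=C(C)C
A3 | alternative 2 | 2-(2,2-dibromovinyl)-5-(triisopropylsilyloxy)phenol | Oc1cc(O[Si](C(C)C)(C(C)C)C(C)C)ccc1C=C(Br)Br
A4 | alternative 2 | [3,5-dimethoxy-2,6-bis(3-methylbut-2-enyl)phenyl]boronic acid | COc1cc(OC)c(CC=C(C)C)c(B(O)O)c1CC=C(C)C
A5 | alternative 2 | 2-bromo-6-(triisopropylsilyloxy)benzofuran | Brc1cc2ccc(O[Si](C(C)C)(C(C)C)C(C)C)cc2o1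
A6 | alternative 2 | 2-[3,5-dimethoxy-2,6-bis(3-methylbut-2-enyl)phenyl]-6-(triisopropylsilyloxy)benzofuran | COc1cc(OC)c(CC=C(C)C)c(-c2cc3ccc(O[Si](C(C)C)(C(C)C)C(C)C)cc3o2)c1CC=C(C)C
A7 | alternative 3 | (3Z)-1,1-dimethoxy-7-methyl-3-(trimethylsilyloxy)octa-1,3,6-triene | COC(OC)=C/C(O[Si](C)(C)C)=C/CC=C(C)C
A8 | alternative 3 | methyl 3-[6-(triisopropylsilyloxy)benzofuran-2-yl]prop-2-ynoate | COC(=O)C#Cc1cc2ccc(O[Si](C(C)C)(C(C)C)C(C)C)cc2o1
A9 | alternative 3 | methyl 4-hydroxy-6-methoxy-3-(3-methylbut-2-enyl)-2-[6-(triisopropylsilyloxy)benzofuran-2-yl]benzoate | COC(=O)c1c(OC)cc(O)c(CC=C(C)C)c1-c1cc2ccc(O[Si](C(C)C)(C(C)C)C(C)C)cc2o1
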